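**Retrosynthetic overview**
1. Target ⇐ acetylation of the primary OH of (13S)-labdane-8α,15-diol ⇐ Ru–BINAP hydrogenation of the E-13-ene-8α,15-diol (sets C-13) ⇐ HWE/DIBAL on 8α-hydroxy-14,15-dinorlabdan-13-one.
2. Ring B (formed second): cation–olefin cyclisation of a monocyclic tertiary carbinol; the C-10 cation adds to the E-C8=C9 alkene and the C-13 ketone oxygen traps C-8 (C-5 controls C-8, C-9, C-10).
3. Chain of the cyclisation substrate: alkyne methylalumination (E-alkene, C-17) and Cu-catalysed addition to methyl vinyl ketone (C-11 to C-13, C-16).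
4. Ring A (formed first): one-carbon ring expansion of 2,2-dimethylcyclopentanone by a sparteine-derived lithiated carbamate of pent-4-yn-1-ol; the CMe2 ring carbon undergoes a 1,2-shift with loss of carbamate, which sets C-5.
5. Starting materials: pent-4-yn-1-ol, 2,2-dimethylcyclopentanone, but-3-en-2-one.

Assumption: the SMILES is read as (5S,8R,9R,10S,13S)-8α-hydroxylabdan-15-yl acetate (sclareol-type decalin); labdane numbering is used in the comments.

**Step 1**
Reactants: 1 pent-4-yn-1-ol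
Product: 3 5-(trimethylsilyl)pent-4-yn-1-yl N,N-diisopropylcarbamate, via pent-4-yn-1-yl N,N-diisopropylcarbamate 2 (not isolated)
Conditions: NaH, THF, 0 °C; iPr2NCOCl, reflux; cool to −78 °C, n-BuLi; TMSCl, −78 → 23 °C (one pot)
Reagents that add atoms: N,N-diisopropylcarbamoyl chloride CC(C)N(C(C)C)C(Cl)=O; chlorotrimethylsilane C[Si](C)(C)Cl
Why: O-carbamoylation of the alkoxide, then deprotonation of the terminal alkyne (the hindered carbamate is inert to n-BuLi at −78 °C) and C-silylation, which masks the acidic C–H for step 2 (carbamate formation, acetylide silylation).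

**Step 2**
Reactants: 3 5-(trimethylsilyl)pent-4-yn-1-yl N,N-diisopropylcarbamate; 4 2,2-dimethylcyclopentan-1-one
Product: 7 (2S)-3,3-dimethyl-2-[4-(trimethylsilyl)but-3-yn-1-yl]cyclohexan-1-one, via lithiated carbamate 5 (not isolated), via lithium alkoxide adduct 6 (not isolated)
Conditions: s-BuLi, (+)-sparteine, Et2O, −78 °C, 5 h; 4, −78 °C, 2 h; then Me2AlCl (2.5 equiv, toluene), −78 → 23 °C
Reagents that add atoms: none
Why: Proposed new method: (+)-sparteine-directed deprotonation (Hoppe lithiation) removes the pro-R proton to give the configurationally stable (R)-lithio carbamate 5, which adds to ketone 4 with retention to give (S)-6; Me2AlCl exchanges Li for Al at the alkoxide and activates the carbamate carbonyl, so the antiperiplanar, more electron-rich quaternary ring carbon (CMe2) migrates to the carbinyl carbon with inversion while the carbamate leaves, a semipinacol-type ring expansion that gives the (S) α-centre (labdane C-5); the closest known reactions are the organoaluminium-promoted semipinacol rearrangement of 2-sulfonyloxy alcohols and the 1,2-metallate rearrangement of lithiated-carbamate boronate complexes.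

**Step 3**
Reactants: 7 (2S)-3,3-dimethyl-2-[4-(trimethylsilyl)but-3-yn-1-yl]cyclohexan-1-one
Product: 9 (2S)-2-(but-3-yn-1-yl)-1,3,3-trimethylcyclohexan-1-ol, via silylalkynyl carbinol 8 (not isolated)
Conditions: MeMgBr, CeCl3, THF, −78 → 0 °C; then MeOH, K2CO3, 23 °C
Reagents that add atoms: methylmagnesium bromide C[Mg]Br
Why: Cerium-mediated Grignard 1,2-addition to the hindered ketone without enolisation, then methanolysis of the C(sp)–Si bond; the new carbinol centre (both epimers) is unimportant because it is ionised in step 5.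

**Step 4**
Reactants: 9 (2S)-2-(but-3-yn-1-yl)-1,3,3-trimethylcyclohexan-1-ol; 10 but-3-en-2-one
Product: 12 (5E)-8-[(1S)-2-hydroxy-2,6,6-trimethylcyclohexyl]-6-methyloct-5-en-2-one, via alkenylalane 11 (not isolated)
Conditions: Me3Al (3.5 equiv), Cp2ZrCl2 (20 mol %), CH2Cl2, 0 → 23 °C; then THF, CuBr·SMe2 (10 mol %), 10 (3 equiv), −30 → 0 °C; aq. NH4Cl
Reagents that add atoms: trimethylaluminium C[Al](C)C
Why: Zirconium-catalysed syn-methylalumination (Negishi carboalumination) puts CH3 on the internal and Al on the terminal alkyne carbon, which fixes the E trisubstituted alkene, and Cu(I)-catalysed conjugate addition transfers the alkenyl group to the enone.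

**Step 5**
Reactants: 12 (5E)-8-[(1S)-2-hydroxy-2,6,6-trimethylcyclohexyl]-6-methyloct-5-en-2-one
Product: 14 4-[(1R,2R,4aS,8aS)-2-hydroxy-2,5,5,8a-tetramethyldecahydronaphthalen-1-yl]butan-2-one, via sclareol oxide 13 (not isolated)
Conditions: TfOH (2 equiv), 2-nitropropane, −78 °C, 30 min; then THF–1 M aq. HCl, 23 °C
Reagents that add atoms: water O
Why: Acid ionises both carbinol epimers to the same C-10 cation, which closes ring B on the E-alkene through a chair transition state with the C-5 chain equatorial (cation–olefin cyclisation, trans ring fusion, 9β side chain), the ketone oxygen captures the C-8 cation anti to the new C-9–C-10 bond (8α-O, 8β-CH3), and aqueous acid hydrolyses the resulting enol ether 13 to the hydroxy ketone.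

**Step 6**
Reactants: 14 4-[(1R,2R,4aS,8aS)-2-hydroxy-2,5,5,8a-tetramethyldecahydronaphthalen-1-yl]butan-2-one
Product: 15 ethyl (2E)-5-[(1R,2R,4aS,8aS)-2-hydroxy-2,5,5,8a-tetramethyldecahydronaphthalen-1-yl]-3-methylpent-2-enoate
Conditions: (EtO)2P(O)CH2CO2Et, NaH (excess), THF, 0 → 50 °C; chromatography to remove the Z isomer
Reagents that add atoms: triethyl phosphonoacetate CCOC(=O)CP(=O)(OCC)OCC
Why: Horner–Wadsworth–Emmons olefination of the methyl ketone gives mainly the E enoate (expected about 5:1), with the tertiary alkoxide as a spectator.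

**Step 7**
Reactants: 15 ethyl (2E)-5-[(1R,2R,4aS,8aS)-2-hydroxy-2,5,5,8a-tetramethyldecahydronaphthalen-1-yl]-3-methylpent-2-enoate
Product: 16 (1R,2R,4aS,8aS)-1-[(3E)-5-hydroxy-3-methylpent-3-en-1-yl]-2,5,5,8a-tetramethyldecahydronaphthalen-2-ol
Conditions: DIBAL-H (3.5 equiv), CH2Cl2, −78 → 0 °C; Rochelle salt work-up
Reagents that add atoms: none
Why: DIBAL-H 1,2-reduction of the conjugated ester to the allylic alcohol leaves the alkene and its E geometry untouched.

**Step 8**
Reactants: 16 (1R,2R,4aS,8aS)-1-[(3E)-5-hydroxy-3-methylpent-3-en-1-yl]-2,5,5,8a-tetramethyldecahydronaphthalen-2-ol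
Product: 17 (1R,2R,4aS,8aS)-1-[(3S)-5-hydroxy-3-methylpentyl]-2,5,5,8a-tetramethyldecahydronaphthalen-2-ol
Conditions: Ru(OAc)2[(R)-BINAP] (1 mol %), H2 (100 atm), MeOH–H2O 95:5, 20 °C
Reagents that add atoms: none
Why: Noyori Ru–BINAP asymmetric hydrogenation of an E allylic alcohol (the geraniol-to-citronellol case); the primary OH binds Ru and the (R)-ligand delivers H2 to the face that gives (13S), under catalyst control remote from the decalin.

**Step 9**
Reactants: 17 (1R,2R,4aS,8aS)-1-[(3S)-5-hydroxy-3-methylpentyl]-2,5,5,8a-tetramethyldecahydronaphthalen-2-ol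
Product: 18 (3S)-5-[(1R,2R,4aS,8aS)-2-hydroxy-2,5,5,8a-tetramethyldecahydronaphthalen-1-yl]-3-methylpentyl acetate
Conditions: Ac2O (1.2 equiv), pyridine, CH2Cl2, 0 → 23 °C
Reagents that add atoms: acetic anhydride CC(=O)OC(C)=O
Why: Selective O-acetylation of the primary alcohol; the hindered tertiary C-8 alcohol does not react with Ac2O/pyridine without DMAP.

**Compound list**
1 | pent-4-yn-1-ol | C#CCCCO | starting material
2 | pent-4-yn-1-yl N,N-diisopropylcarbamate | C#CCCCOC(=O)N(C(C)C)C(C)C | intermediate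
3 | 5-(trimethylsilyl)pent-4-yn-1-yl N,N-diisopropylcarbamate | C[Si](C)(C)C#CCCCOC(=O)N(C(C)C)C(C)C | intermediate
4 | 2,2-dimethylcyclopentan-1-one | CC1(C)CCCC1=O | starting material
5 | (1R)-1-lithio-5-(trimethylsilyl)pent-4-yn-1-yl N,N-diisopropylcarbamate, (+)-sparteine complex | [Li][C@H](CCC#C[Si](C)(C)C)OC(=O)N(C(C)C)C(C)C | intermediate
6 | lithium 1-[(1S)-1-(diisopropylcarbamoyloxy)-5-(trimethylsilyl)pent-4-yn-1-yl]-2,2-dimethylcyclopentan-1-olate (both carbinol epimers) | [Li+].[O-]C1(CCCC1(C)C)[C@H](CCC#C[Si](C)(C)C)OC(=O)N(C(C)C)C(C)C | intermediate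
7 | (2S)-3,3-dimethyl-2-[4-(trimethylsilyl)but-3-yn-1-yl]cyclohexan-1-one | O=C1CCCC(C)(C)[C@@H]1CCC#C[Si](C)(C)C | intermediate
8 | (2S)-1,3,3-trimethyl-2-[4-(trimethylsilyl)but-3-yn-1-yl]cyclohexan-1-ol (both C-1 epimers) | CC1(O)CCCC(C)(C)[C@@H]1CCC#C[Si](C)(C)C | intermediate
9 | (2S)-2-(but-3-yn-1-yl)-1,3,3-trimethylcyclohexan-1-ol (both C-1 epimers) | CC1(O)CCCC(C)(C)[C@@H]1CCC#C | intermediate
10 | but-3-en-2-one (methyl vinyl ketone) | CC(=O)C=C | starting material
11 | (E)-alkenyl(dimethyl)alane of 9: Me2Al on the terminal alkene carbon cis to the new CH3, carbinol as its O–AlMe2 alkoxide | CC1(O[Al](C)C)CCCC(C)(C)[C@@H]1CC/C(C)=C/[Al](C)C | intermediate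
12 | (5E)-8-[(1S)-2-hydroxy-2,6,6-trimethylcyclohexyl]-6-methyloct-5-en-2-one (both carbinol epimers) | CC1(O)CCCC(C)(C)[C@@H]1CC/C(C)=C/CCC(C)=O | intermediate
13 | sclareol oxide, (5S,8R,9R,10S)-8α,13-epoxy-14,15-dinorlabd-12-ene | CC1=CC[C@@H]2[C@@]3(C)CCCC(C)(C)[C@@H]3CC[C@@]2(C)O1 | intermediate
14 | 4-[(1R,2R,4aS,8aS)-2-hydroxy-2,5,5,8a-tetramethyldecahydronaphthalen-1-yl]butan-2-one (8α-hydroxy-14,15-dinorlabdan-13-one) | CC(=O)CC[C@@H]1[C@@]2(C)CCCC(C)(C)[C@@H]2CC[C@@]1(C)O | intermediate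
15 | ethyl (2E)-5-[(1R,2R,4aS,8aS)-2-hydroxy-2,5,5,8a-tetramethyldecahydronaphthalen-1-yl]-3-methylpent-2-enoate | CCOC(=O)/C=C(\C)CC[C@@H]1[C@@]2(C)CCCC(C)(C)[C@@H]2CC[C@@]1(C)O | intermediate
16 | (1R,2R,4aS,8aS)-1-[(3E)-5-hydroxy-3-methylpent-3-en-1-yl]-2,5,5,8a-tetramethyldecahydronaphthalen-2-ol | OC/C=C(\C)CC[C@@H]1[C@@]2(C)CCCC(C)(C)[C@@H]2CC[C@@]1(C)O | intermediate
17 | (1R,2R,4aS,8aS)-1-[(3S)-5-hydroxy-3-methylpentyl]-2,5,5,8a-tetramethyldecahydronaphthalen-2-ol ((13S)-labdane-8α,15-diol) | OCC[C@@H](C)CC[C@@H]1[C@@]2(C)CCCC(C)(C)[C@@H]2CC[C@@]1(C)O | intermediate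
18 | (3S)-5-[(1R,2R,4aS,8aS)-2-hydroxy-2,5,5,8a-tetramethyldecahydronaphthalen-1-yl]-3-methylpentyl acetate | CC(=O)OCC[C@@H](C)CC[C@@H]1[C@@]2(C)CCCC(C)(C)[C@@H]2CC[C@@]1(C)O | target

**Step count and risks**
Total step count: 9. Longest linear sequence: 9 steps (from pent-4-yn-1-ol; fully linear).

Three steps most likely to fail:

Step 2 (the proposed new ring expansion). The open points are addition of the lithiated carbamate to a hindered, enolisable ketone, whether a carbamate leaves under aluminium activation, and whether the CMe2 carbon migrates in preference to the CH2 carbon. The fallback uses known chemistry and sets out from 3 and 4. The same lithiation and addition are quenched with aqueous NH4Cl to give (1S)-1-(1-hydroxy-2,2-dimethylcyclopentyl)-5-(trimethylsilyl)pent-4-yn-1-yl N,N-diisopropylcarbamate F1. LiAlH4 in refluxing THF removes the carbamoyl group to give 1-[(1S)-1-hydroxy-5-(trimethylsilyl)pent-4-yn-1-yl]-2,2-dimethylcyclopentan-1-ol F2. MsCl/Et3N at −20 °C sulfonylates only the secondary OH to give (1S)-1-(1-hydroxy-2,2-dimethylcyclopentyl)-5-(trimethylsilyl)pent-4-yn-1-yl methanesulfonate F3. Et3Al in CH2Cl2 at −78 °C then effects the established organoaluminium-promoted semipinacol shift with inversion, and the route is rejoined at 7.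

Step 5 (cyclisation). The C-10 cation can lose H-5 before ring closure, which would erode the configuration set in step 2, and the chain alkene or ketone can be protonated first. The fallback sets out from 7 and starts the cyclisation from an exocyclic alkene instead of a carbinol, as is documented for optically active γ-dihydroionone-type substrates that keep their ring stereocentre. Wittig methylenation (Ph3P=CH2, THF) gives {4-[(1S)-2,2-dimethyl-6-methylidenecyclohexyl]but-1-yn-1-yl}trimethylsilane F4. K2CO3/MeOH gives (2S)-2-(but-3-yn-1-yl)-1,1-dimethyl-3-methylidenecyclohexane F5. Methylalumination as in step 4 gives the (E)-alkenyl(dimethyl)alane F6, and Cu-catalysed addition to 10 gives (5E)-8-[(1S)-2,2-dimethyl-6-methylidenecyclohexyl]-6-methyloct-5-en-2-one F7. FSO3H in 2-nitropropane at −78 °C followed by the same aqueous acid treatment returns the route to 14 (through 13).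

Step 6 (HWE). A methyl ketone gives an E/Z mixture that must be separated before the stereospecific hydrogenation, and the C-8 alkoxide can add to the enoate. The fallback sets out from 14 and builds the E-alkene by carbometalation instead of olefination. LDA then ClP(O)(OEt)2 gives diethyl 4-[(1R,2R,4aS,8aS)-2-hydroxy-2,5,5,8a-tetramethyldecahydronaphthalen-1-yl]but-1-en-2-yl phosphate F8. Excess LDA eliminates it to (1R,2R,4aS,8aS)-1-(but-3-yn-1-yl)-2,5,5,8a-tetramethyldecahydronaphthalen-2-ol F9. Me3Al/Cp2ZrCl2 gives the (E)-alkenyl(dimethyl)alane F10, which is trapped with paraformaldehyde to rejoin the route at 16 as the E isomer only, bypassing 15.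

**Further compounds**
F1 | step 2 | (1S)-1-(1-hydroxy-2,2-dimethylcyclopentyl)-5-(trimethylsilyl)pent-4-yn-1-yl N,N-diisopropylcarbamate | OC1(CCCC1(C)C)[C@H](CCC#C[Si](C)(C)C)OC(=O)N(C(C)C)C(C)C
F2 | step 2 | 1-[(1S)-1-hydroxy-5-(trimethylsilyl)pent-4-yn-1-yl]-2,2-dimethylcyclopentan-1-ol | OC1(CCCC1(C)C)[C@H](CCC#C[Si](C)(C)C)O
F3 | step 2 | (1S)-1-(1-hydroxy-2,2-dimethylcyclopentyl)-5-(trimethylsilyl)pent-4-yn-1-yl methanesulfonate | OC1(CCCC1(C)C)[C@H](CCC#C[Si](C)(C)C)OS(C)(=O)=O
F4 | step 5 | {4-[(1S)-2,2-dimethyl-6-methylidenecyclohexyl]but-1-yn-1-yl}trimethylsilane | C=C1CCCC(C)(C)[C@@H]1CCC#C[Si](C)(C)C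
F5 | step 5 | (2S)-2-(but-3-yn-1-yl)-1,1-dimethyl-3-methylidenecyclohexane | C=C1CCCC(C)(C)[C@@H]1CCC#C
F6 | step 5 | (E)-alkenyl(dimethyl)alane of F5 | C=C1CCCC(C)(C)[C@@H]1CC/C(C)=C/[Al](C)C
F7 | step 5 | (5E)-8-[(1S)-2,2-dimethyl-6-methylidenecyclohexyl]-6-methyloct-5-en-2-one | C=C1CCCC(C)(C)[C@@H]1CC/C(C)=C/CCC(C)=O
F8 | step 6 | diethyl 4-[(1R,2R,4aS,8aS)-2-hydroxy-2,5,5,8a-tetramethyldecahydronaphthalen-1-yl]but-1-en-2-yl phosphate | C=C(OP(=O)(OCC)OCC)CC[C@@H]1[C@@]2(C)CCCC(C)(C)[C@@H]2CC[C@@]1(C)O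
F9 | step 6 | (1R,2R,4aS,8aS)-1-(but-3-yn-1-yl)-2,5,5,8a-tetramethyldecahydronaphthalen-2-ol | C#CCC[C@@H]1[C@@]2(C)CCCC(C)(C)[C@@H]2CC[C@@]1(C)O
F10 | step 6 | (E)-alkenyl(dimethyl)alane of F9 (C-8 oxygen as O–AlMe2) | C[Al](C)/C=C(\C)CC[C@@H]1[C@@]2(C)CCCC(C)(C)[C@@H]2CC[C@@]1(C)O[Al](C)C
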